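**Plan**

- Numbering: the target is methyl 2-(dec-8-enyl)tetracyclo[8.2.1.0^3,12.0^6,11]trideca-4,8-diene-7-carboxylate (cyclobutane C1/C2/C3/C12; ring A C3–C6/C11/C12 with C4=C5; cyclopentane C1/C12/C11/C10/C13; ring B C6–C11 with C8=C9). The retrosynthesis cuts C6–C7 and C10–C11 (intramolecular Diels–Alder), then C3–C12 (6π) and C1–C2 (8π), which leaves a linear (E,Z,Z,E)-tetraene ending in a (2E,4E)-dienoate.
- The dienoate C10=C9–C8=C7–CO2Me is not carried as such. It is stored as a trans-3,4-disubstituted cyclobutene with a temporary C7–C10 bond, and this ring is cut at C7–C8 and C9–C10 into acetylene and 5,6-dihydro-2H-pyran-2-one ([2+2] photocycloaddition).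
- Feature that allows this: in ring B the unsubstituted cis-CH=CH unit C8=C9 lies between two sp3 carbons that are 1,4 to each other, C7 carrying the ester carbon and C10 the methylene C13. After the Diels–Alder cut this is an (E,E)-diene, the ring-opened form of a cyclobutene whose two substituents (C=O and CH2CH2O) are the two arms of an unsaturated six-membered lactone; the lactone carbonyl becomes the ester, its CH2 becomes C13 and its OCH2 becomes C1.
- Forward: cyclobutene lactone → trans hydroxy ester → vinyl iodide; side chain → vinyl iodide → butadiyne linchpin (Negishi, then Sonogashira) → cis reduction → eight-membered ring (8π) → cyclobutane and ring A (6π) → cyclobutene opening → cyclopentane and ring B (Diels–Alder).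
- Stereochemistry: the alkene geometries (Takai olefinations, hydrozirconation, zinc reduction, trans-cyclobutene) are translated by the conrotatory 8π, disrotatory 6π, conrotatory 4π and suprafacial Diels–Alder events into all eight stereocentres relative to each other. The absolute configuration comes from resolution of the racemic cascade product on a chiral phase.

Key step: step 1

Remarks on the chemistry:
- The cascade starts from a racemic tetraene and its first lasting stereocentres arise in the 8π step, so it is taken to be racemic; the single enantiomer is therefore collected by chromatography on a chiral phase in the last step.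
- Racemic compounds are marked rac- and their SMILES shows one enantiomer; for the racemic cascade product both enantiomers are written.
- Intermediates that contain both the racemic cyclobutene and the racemic ring system are mixtures of two racemic diastereomers that converge on one dienoate; one is drawn.
- Locants C1–C13 refer to the target numbering above.

**Step 1**
Reactants: 1 5,6-dihydro-2H-pyran-2-one; 2 acetylene
Product: 3 rac-(1R,6S)-3-oxabicyclo[4.2.0]oct-7-en-2-one (cis-fused)
Conditions: C2H2 (sparged, large excess), acetone, hν (medium-pressure Hg lamp, Pyrex), −40 °C, stopped at partial conversion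
Reagents that add atoms: none
Why: Triplet-sensitised excitation of the cyclic enoate 1 (acetone) gives the lactone triplet, which adds to acetylene to a 1,4-biradical that closes after intersystem crossing, so that both bonds to the two acetylene carbons (the future C7–C8 and C9–C10 bonds) are made in one operation. The closest known reaction type is the [2+2] photocycloaddition of 2(5H)-furanones and other α,β-unsaturated lactones or enones with acetylene or ethylene. The four-membered ring is closed as a two-bond cycloaddition across the lactone C=C bond (radical addition, then 1,4-radical recombination), and the alkyne stays at the alkene level so that a cyclobutene results. The two new stereocentres (C1 and C6 of 3) must be cis because the six-membered lactone cannot span a trans-fused cyclobutene; they are temporary and only need to be defined relative to each other. The step needs chemoselectivity for mono-addition over lactone dimerisation and over secondary photoreactions of 3, which should be secured by the large excess of dissolved acetylene at low temperature, the Pyrex filter and interruption at partial conversion; regioselectivity is not an issue because acetylene is symmetrical.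

**Step 2**
Reactants: 3 rac-(1R,6S)-3-oxabicyclo[4.2.0]oct-7-en-2-one
Product: 5 rac-methyl (1S,4S)-4-(2-hydroxyethyl)cyclobut-2-ene-1-carboxylate (trans), via cis-hydroxy ester 4 (not isolated)
Conditions: NaOMe (0.2 equiv), MeOH, 0 °C to rt, monitored; AcOH quench
Reagents that add atoms: methanol (CO)
Why: Methoxide opens the strained lactone to the cis-hydroxy ester 4 and, through reversible enolisation of the ester, equilibrates C1 to the more stable trans isomer 5, which alone cannot relactonise and therefore should accumulate (lactone methanolysis with thermodynamic α-epimerisation), so the trans relationship that later encodes the (E,E)-diene is set here.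

**Step 3**
Reactants: 5 rac-methyl (1S,4S)-4-(2-hydroxyethyl)cyclobut-2-ene-1-carboxylate
Product: 6 rac-methyl (1S,4S)-4-(2-oxoethyl)cyclobut-2-ene-1-carboxylate
Conditions: Dess–Martin periodinane, NaHCO3, CH2Cl2, 0 °C
Reagents that add atoms: none
Why: Dess–Martin oxidation converts the primary alcohol into the aldehyde under buffered, non-basic conditions that should leave the cyclobutene, the ester and the C1 stereocentre untouched.

**Step 4**
Reactants: 6 rac-methyl (1S,4S)-4-(2-oxoethyl)cyclobut-2-ene-1-carboxylate
Product: 7 rac-methyl (1S,4S)-4-[(2E)-3-iodoprop-2-en-1-yl]cyclobut-2-ene-1-carboxylate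
Conditions: CrCl2 (6 equiv), CHI3 (2 equiv), dioxane/THF 6:1, 0 °C to rt
Reagents that add atoms: iodoform (IC(I)I)
Why: In the Takai iodoolefination the gem-dichromium species from CHI3 and CrCl2 adds to the aldehyde and eliminates anti to give the (E)-vinyl iodide, the ester and the strained alkene being inert to CrCl2.

**Step 5**
Reactants: 8 dec-9-yn-1-ol
Product: 9 dec-9-ynal
Conditions: Dess–Martin periodinane, NaHCO3, CH2Cl2, 0 °C to rt
Reagents that add atoms: none
Why: Dess–Martin oxidation of the primary alcohol stops at the aldehyde and tolerates the terminal alkyne.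

**Step 6**
Reactants: 9 dec-9-ynal
Product: 10 (10E)-dodec-10-en-1-yne
Conditions: CrCl2 (8 equiv), CH3CHI2 (2 equiv), THF, rt
Reagents that add atoms: 1,1-diiodoethane (CC(I)I)
Why: Takai–Utimoto ethylidenation with the gem-dichromium reagent from 1,1-diiodoethane should give the (E)-propenyl terminus of the side chain while the terminal alkyne is tolerated.

**Step 7**
Reactants: 10 (10E)-dodec-10-en-1-yne
Product: 12 (1E,10E)-1-iodododeca-1,10-diene, via alkenylzirconocene 11 (not isolated)
Conditions: Cp2Zr(H)Cl (1.2 equiv), THF, rt; then I2, 0 °C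
Reagents that add atoms: iodine (II)
Why: Hydrozirconation with the Schwartz reagent adds Zr–H syn and at the terminal carbon of the alkyne much faster than to the internal alkene, and iodinolysis of the C–Zr bond with retention should give the (E)-iodide as a single isomer.

**Step 8**
Reactants: 12 (1E,10E)-1-iodododeca-1,10-diene; 13 1,4-bis(trimethylsilyl)buta-1,3-diyne
Product: 16 trimethyl[(5E,14E)-hexadeca-5,14-diene-1,3-diyn-1-yl]silane, via lithium acetylide 14 (not isolated), via alkynylzinc bromide 15 (not isolated)
Conditions: 13, MeLi·LiBr (1.0 equiv), THF, rt; ZnBr2, 0 °C; then 12, Pd(PPh3)4 (5 mol %), THF, rt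
Reagents that add atoms: none
Why: MeLi·LiBr removes one silyl group of 13 selectively, and transmetalation to zinc followed by zerovalent-palladium-catalysed Negishi coupling with the vinyl iodide forms the sp–sp2 bond with retention of the E geometry.

**Step 9**
Reactants: 16 trimethyl[(5E,14E)-hexadeca-5,14-diene-1,3-diyn-1-yl]silane; 7 rac-methyl (1S,4S)-4-[(2E)-3-iodoprop-2-en-1-yl]cyclobut-2-ene-1-carboxylate
Product: 18 rac-methyl (1S,4S)-4-[(2E,8E,17E)-nonadeca-2,8,17-triene-4,6-diyn-1-yl]cyclobut-2-ene-1-carboxylate, via terminal enediyne 17 (not isolated)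
Conditions: K2CO3 (cat.), MeOH/THF, 0 °C; then 7, Pd(PPh3)4 (5 mol %), CuI (10 mol %), i-Pr2NH, THF, rt, degassed
Reagents that add atoms: none
Why: Methanolysis of the alkynylsilane liberates the sensitive terminal diyne 17 only in solution, and Sonogashira coupling with vinyl iodide 7 joins the two halves with retention of both alkene geometries at room temperature, below the opening temperature of the trans-cyclobutene.

**Step 10**
Reactants: 18 rac-methyl (1S,4S)-4-[(2E,8E,17E)-nonadeca-2,8,17-triene-4,6-diyn-1-yl]cyclobut-2-ene-1-carboxylate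
Product: 23 rac-methyl (1S,2S,3R,6R,7R,10S,11S,12S)-2-[(8E)-dec-8-en-1-yl]tetracyclo[8.2.1.0^3,12.0^6,11]trideca-4,8-diene-7-carboxylate, via tetraene 19 (not isolated), via cyclooctatriene 20 (not isolated), via bicyclooctadiene 21 (not isolated), via dienoate 22 (not isolated)
Conditions: Zn dust activated with Cu(OAc)2 and AgNO3, MeOH/H2O 1:1, 25–40 °C, dark; filtration and extraction; then toluene (2 mM), BHT, 110 °C, sealed tube
Reagents that add atoms: none
Why: Activated zinc reduces only the conjugated diyne and does so cis (Boland reduction), the resulting (E,Z,Z,E)-tetraene 19 should close at room temperature by conrotatory 8π electrocyclisation to the trans-disubstituted cyclooctatriene 20 (C1, C2) and then by disrotatory 6π electrocyclisation to the cis-fused bicyclooctadiene 21 (C3, C12), and heating should open the trans-cyclobutene conrotatorily with both substituents outward to the (2E,4E)-dienoate 22, which adds to the ring double bond C6=C11 from the face of its one-carbon tether in an intramolecular Diels–Alder reaction that sets C6, C7, C10 and C11 (suprafacial addition to the cis ring alkene and E,E-diene geometry), while the 6π closure mode that puts the diene on the wrong face reverts through 20.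

**Step 11**
Reactants: 23 rac-methyl (1S,2S,3R,6R,7R,10S,11S,12S)-2-[(8E)-dec-8-en-1-yl]tetracyclo[8.2.1.0^3,12.0^6,11]trideca-4,8-diene-7-carboxylate
Product: 24 methyl (1S,2S,3R,6R,7R,10S,11S,12S)-2-[(8E)-dec-8-en-1-yl]tetracyclo[8.2.1.0^3,12.0^6,11]trideca-4,8-diene-7-carboxylate (CNP0133550.1)
Conditions: preparative HPLC on cellulose tris(3,5-dimethylphenylcarbamate), hexane/2-propanol
Reagents that add atoms: none
Why: The enantiomers of the non-polar ester are separated physically on a polysaccharide chiral phase (chromatographic resolution), which supplies the absolute configuration of all eight stereocentres at once because their relative configuration was fixed in step 10.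

**Compound list**

1 | 5,6-dihydro-2H-pyran-2-one | O=C1C=CCCO1 | starting material
2 | acetylene | C#C | starting material
3 | rac-(1R,6S)-3-oxabicyclo[4.2.0]oct-7-en-2-one (cis-fused) | O=C1OCC[C@H]2C=C[C@@H]12 | intermediate
4 | rac-methyl (1R,4S)-4-(2-hydroxyethyl)cyclobut-2-ene-1-carboxylate (cis; not isolated) | COC(=O)[C@@H]1C=C[C@@H]1CCO | intermediate
5 | rac-methyl (1S,4S)-4-(2-hydroxyethyl)cyclobut-2-ene-1-carboxylate (trans) | COC(=O)[C@H]1C=C[C@@H]1CCO | intermediate
6 | rac-methyl (1S,4S)-4-(2-oxoethyl)cyclobut-2-ene-1-carboxylate | COC(=O)[C@H]1C=C[C@@H]1CC=O | intermediate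
7 | rac-methyl (1S,4S)-4-[(2E)-3-iodoprop-2-en-1-yl]cyclobut-2-ene-1-carboxylate | COC(=O)[C@H]1C=C[C@@H]1C/C=C/I | intermediate
8 | dec-9-yn-1-ol | OCCCCCCCCC#C | starting material
9 | dec-9-ynal | O=CCCCCCCCC#C | intermediate
10 | (10E)-dodec-10-en-1-yne | C#CCCCCCCC/C=C/C | intermediate
11 | chlorobis(cyclopentadienyl)[(1E,10E)-dodeca-1,10-dien-1-yl]zirconium (not isolated) | C/C=C/CCCCCCC/C=C/[Zr](Cl)(C1C=CC=C1)C2C=CC=C2 | intermediate
12 | (1E,10E)-1-iodododeca-1,10-diene | C/C=C/CCCCCCC/C=C/I | intermediate
13 | 1,4-bis(trimethylsilyl)buta-1,3-diyne | C[Si](C)(C)C#CC#C[Si](C)(C)C | starting material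
14 | [4-(trimethylsilyl)buta-1,3-diyn-1-yl]lithium (not isolated) | [Li]C#CC#C[Si](C)(C)C | intermediate
15 | bromo[4-(trimethylsilyl)buta-1,3-diyn-1-yl]zinc (not isolated) | Br[Zn]C#CC#C[Si](C)(C)C | intermediate
16 | trimethyl[(5E,14E)-hexadeca-5,14-diene-1,3-diyn-1-yl]silane | C/C=C/CCCCCCC/C=C/C#CC#C[Si](C)(C)C | intermediate
17 | (5E,14E)-hexadeca-5,14-diene-1,3-diyne (not isolated) | C/C=C/CCCCCCC/C=C/C#CC#C | intermediate
18 | rac-methyl (1S,4S)-4-[(2E,8E,17E)-nonadeca-2,8,17-triene-4,6-diyn-1-yl]cyclobut-2-ene-1-carboxylate | COC(=O)[C@H]1C=C[C@@H]1C/C=C/C#CC#C/C=C/CCCCCCC/C=C/C | intermediate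
19 | rac-methyl (1S,4S)-4-[(2E,4Z,6Z,8E,17E)-nonadeca-2,4,6,8,17-pentaen-1-yl]cyclobut-2-ene-1-carboxylate (not isolated) | COC(=O)[C@H]1C=C[C@@H]1C/C=C/C=C\C=C/C=C/CCCCCCC/C=C/C | intermediate
20 | methyl trans-4-{[8-((8E)-dec-8-en-1-yl)cycloocta-2,4,6-trien-1-yl]methyl}cyclobut-2-ene-1-carboxylate, ring substituents at C1 and C8 of the eight-membered ring trans (two racemic diastereomers, one drawn; not isolated) | C/C=C/CCCCCCC[C@@H]1C=CC=CC=C[C@H]1C[C@H]2C=C[C@@H]2C(=O)OC | intermediate
21 | methyl trans-4-{[8-((8E)-dec-8-en-1-yl)bicyclo[4.2.0]octa-2,4-dien-7-yl]methyl}cyclobut-2-ene-1-carboxylate, cis ring fusion, C7 substituent on the face of the six-membered ring, C8 substituent on the opposite face (two racemic diastereomers, one drawn; not isolated) | C/C=C/CCCCCCC[C@@H]1[C@H]2C=CC=C[C@H]2[C@H]1C[C@H]3C=C[C@@H]3C(=O)OC | intermediate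
22 | rac-methyl (2E,4E)-6-[8-((8E)-dec-8-en-1-yl)bicyclo[4.2.0]octa-2,4-dien-7-yl]hexa-2,4-dienoate, relative configuration of the bicycle as in 21 (not isolated) | C/C=C/CCCCCCC[C@@H]1[C@H]2C=CC=C[C@H]2[C@H]1C/C=C/C=C/C(=O)OC | intermediate
23 | rac-methyl (1S,2S,3R,6R,7R,10S,11S,12S)-2-[(8E)-dec-8-en-1-yl]tetracyclo[8.2.1.0^3,12.0^6,11]trideca-4,8-diene-7-carboxylate (both enantiomers written) | C/C=C/CCCCCCC[C@@H]1[C@H]2C=C[C@@H]3[C@@H]4[C@H]2[C@H]1C[C@H]4C=C[C@H]3C(=O)OC.C/C=C/CCCCCCC[C@H]1[C@@H]2C=C[C@H]3[C@H]4[C@@H]2[C@@H]1C[C@@H]4C=C[C@@H]3C(=O)OC | intermediate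
24 | methyl (1S,2S,3R,6R,7R,10S,11S,12S)-2-[(8E)-dec-8-en-1-yl]tetracyclo[8.2.1.0^3,12.0^6,11]trideca-4,8-diene-7-carboxylate (CNP0133550.1) | C/C=C/CCCCCCC[C@@H]1[C@H]2C=C[C@@H]3[C@@H]4[C@H]2[C@H]1C[C@H]4C=C[C@H]3C(=O)OC | target

**Step count and risks**

Total step count: 11. Longest linear sequence: 7 steps (steps 1–4 and 9–11, or steps 5–11).

Steps most likely to fail:

Step 10. The hot stage superimposes cyclobutene opening, the reversible 6π/8π manifold and possible hydrogen shifts, and the zinc reduction may stall at the enyne stage, so the telescoped sequence may give mixtures that cannot be separated. The fallback separates the events and sets out from 18. The cyclobutene alone is opened first (toluene, 90 °C) to methyl (2E,4E,7E,13E,22E)-tetracosa-2,4,7,13,22-pentaene-9,11-diynoate F1. With no strained alkene left, the diyne is semi-hydrogenated over Pd on CaCO3 poisoned with Pb(OAc)2 (quinoline, H2) to methyl (2E,4E,7E,9Z,11Z,13E,22E)-tetracosa-2,4,7,9,11,13,22-heptaenoate F2. F2 should close at room temperature through rac-methyl (2E,4E)-6-[trans-8-((8E)-dec-8-en-1-yl)cycloocta-2,4,6-trien-1-yl]hexa-2,4-dienoate F3 to the bicyclooctadiene dienoate, so the fallback comes back to the route at 22. Compound 22 is then isolated and heated on its own (toluene, 100 °C) to 23.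

Step 1. Acetylene is a poor trap for the lactone triplet, so lactone dimerisation and secondary photochemistry of the cyclobutene may outrun the cycloaddition. The fallback sets out from 1 and uses an alkene in place of the alkyne: sensitised [2+2] photocycloaddition with (Z)-1,2-dichloroethene (acetone, hν, Pyrex) to rac-7,8-dichloro-3-oxabicyclo[4.2.0]octan-2-one F4 (cis-fused, chloride epimers). Reductive 1,2-elimination with Zn dust in ethanol at reflux then comes back to the route at 3.

Step 4. The chromium olefination of an α-unbranched aldehyde may lose E/Z selectivity, and the Z-iodide would carry through to the wrong (cis-disubstituted) ring series after the 8π step. The fallback sets out from 6 and builds the alkene by a stereospecific route. Ohira–Bestmann homologation (dimethyl (1-diazo-2-oxopropyl)phosphonate, K2CO3, MeOH) gives rac-methyl (1S,4S)-4-(prop-2-yn-1-yl)cyclobut-2-ene-1-carboxylate F5. Syn-hydrozirconation with Cp2Zr(H)Cl (THF, rt) gives the alkenylzirconocene chlorobis(cyclopentadienyl){(1E)-3-[(1S,4S)-4-(methoxycarbonyl)cyclobut-2-en-1-yl]prop-1-en-1-yl}zirconium F6, and iodinolysis (I2, 0 °C) comes back to the route at 7 as the single E isomer.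

Further compounds
F1 | step 10 | methyl (2E,4E,7E,13E,22E)-tetracosa-2,4,7,13,22-pentaene-9,11-diynoate | COC(=O)/C=C/C=C/C/C=C/C#CC#C/C=C/CCCCCCC/C=C/C
F2 | step 10 | methyl (2E,4E,7E,9Z,11Z,13E,22E)-tetracosa-2,4,7,9,11,13,22-heptaenoate | COC(=O)/C=C/C=C/C/C=C/C=C\C=C/C=C/CCCCCCC/C=C/C
F3 | step 10 | rac-methyl (2E,4E)-6-[trans-8-((8E)-dec-8-en-1-yl)cycloocta-2,4,6-trien-1-yl]hexa-2,4-dienoate | C/C=C/CCCCCCC[C@@H]1C=CC=CC=C[C@H]1C/C=C/C=C/C(=O)OC
F4 | step 1 | rac-7,8-dichloro-3-oxabicyclo[4.2.0]octan-2-one (cis-fused, chloride epimers) | O=C1OCC[C@H]2C(Cl)C(Cl)[C@@H]12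
F5 | step 4 | rac-methyl (1S,4S)-4-(prop-2-yn-1-yl)cyclobut-2-ene-1-carboxylate | COC(=O)[C@H]1C=C[C@@H]1CC#C
F6 | step 4 | chlorobis(cyclopentadienyl){(1E)-3-[(1S,4S)-4-(methoxycarbonyl)cyclobut-2-en-1-yl]prop-1-en-1-yl}zirconium | COC(=O)[C@H]1C=C[C@@H]1C/C=C/[Zr](Cl)(C2C=CC=C2)C3C=CC=C3
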